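The plan cuts the C3–C4 bond of the tetrahydrofuran ring, the bond between the two methyl-bearing carbons. Because C3 and C4 each carry one methyl and their hydrogens are cis, the bond is made as a tetrasubstituted C3=C4 double bond: ring-closing metathesis of the methacrylate of an (R)-1-aryl-2-methylallyl alcohol closes a butenolide in which O1, C2 (as lactone carbonyl) and the C5 aryl stereocentre are already in place. Syn-hydrogenation anti to the C5 aryl then sets C3 and C4, aryllithium addition and ionic reduction set C2 on the same open face (all-cis ring), and the erythro aryloxypropanol arm is attached last by Mitsunobu inversion and chelation-controlled reduction.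

Key step: step 4

Remark: the SMILES is read as an all-cis (2S,3R,4S,5R) tetrahydrofuran with an erythro (1R,2S) arm; aryl bromide 9, isopropenylmagnesium bromide solution and recombinant benzaldehyde lyase are taken as purchasable.

Step 1
Reactants: 1 3,4-dimethoxybenzaldehyde (veratraldehyde); 2 isopropenylmagnesium bromide
Product: 3 rac-1-(3,4-dimethoxyphenyl)-2-methylprop-2-en-1-ol
Conditions: THF, 0 °C; then aq. NH4Cl
Reagents that add atoms: none
Why: Grignard 1,2-addition of the isopropenyl group to the aldehyde should give the allylic benzylic alcohol, racemic at the new carbinol centre.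

Step 2
Reactants: 3 rac-1-(3,4-dimethoxyphenyl)-2-methylprop-2-en-1-ol
Product: 4 (R)-1-(3,4-dimethoxyphenyl)-2-methylprop-2-en-1-ol
Conditions: Ti(OiPr)4 (10 mol%), D-(−)-diisopropyl tartrate (15 mol%), t-BuOOH (0.6 equiv), 4 Å molecular sieves, CH2Cl2, −20 °C, stopped near 55% conversion
Reagents that add atoms: none
Why: Sharpless kinetic resolution, in which the D-(−)-tartrate catalyst should epoxidise the (S)-alcohol much faster (fast enantiomer gives the erythro epoxy alcohol on the tartrate-dictated face), so the (R)-alcohol is recovered in high ee.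

Step 3
Reactants: 4 (R)-1-(3,4-dimethoxyphenyl)-2-methylprop-2-en-1-ol; 5 methacryloyl chloride
Product: 6 (R)-1-(3,4-dimethoxyphenyl)-2-methylprop-2-en-1-yl 2-methylprop-2-enoate
Conditions: Et3N, DMAP (cat.), CH2Cl2, 0 °C
Reagents that add atoms: none
Why: DMAP-catalysed O-acylation of the secondary alcohol under basic conditions, which does not touch the C–O stereocentre.

Step 4
Reactants: 6 (R)-1-(3,4-dimethoxyphenyl)-2-methylprop-2-en-1-yl 2-methylprop-2-enoate
Product: 7 (S)-5-(3,4-dimethoxyphenyl)-3,4-dimethylfuran-2(5H)-one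
Conditions: RuCl2(=CH-C6H4-2-OiPr)(L), L = 1,3-bis(2-methylphenyl)imidazolidin-2-ylidene (10 mol%), toluene (0.005 M), 80 °C, argon sparge
Reagents that add atoms: none
Why: Ring-closing olefin metathesis by the metallacyclobutane mechanism: the ruthenium alkylidene loads onto one 1,1-disubstituted alkene of 6, the tethered second alkene closes a ruthenacyclobutane, and cycloreversion should release the tetrasubstituted C3=C4 bond of 7 together with ethylene. The closest known reaction types are ring-closing metathesis of dimethallyl substrates to tetrasubstituted five-membered cycloalkenes and of acrylate esters of allylic alcohols to butenolides, for which ruthenium catalysts with small N-aryl groups were designed. The five-membered lactone closes by intramolecular metathesis between the methacrylate alkene and the isopropenyl alkene, the ester being the tether that already contains O1, C2 and C5. No stereocentre is created, and the C5 stereocentre from step 2 should survive because the medium is neutral and non-ionising, which a base-mediated condensation to the same butenolide would not guarantee for this acidic benzylic position (the descriptor changes from R to S only through CIP priorities). The step needs ring closure to outrun dimerisation and alkene isomerisation, which is secured by high dilution, removal of ethylene in the argon stream and the reluctance of both gem-disubstituted alkenes to homodimerise.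

Step 5
Reactants: 7 (S)-5-(3,4-dimethoxyphenyl)-3,4-dimethylfuran-2(5H)-one
Product: 8 (3R,4S,5R)-5-(3,4-dimethoxyphenyl)-3,4-dimethyldihydrofuran-2(3H)-one (all-cis)
Conditions: H2 (4 bar), Rh/Al2O3 (5 wt% Rh), EtOAc, rt
Reagents that add atoms: none
Why: Heterogeneous syn-hydrogenation should add both hydrogens to the butenolide face opposite the C5 aryl, placing the C3 and C4 methyls cis to each other and to the aryl, and rhodium is chosen because it cleaves the benzylic lactone C–O bond far less readily than palladium.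

Step 6
Reactants: 8 (3R,4S,5R)-5-(3,4-dimethoxyphenyl)-3,4-dimethyldihydrofuran-2(3H)-one; 9 1-(benzyloxy)-4-bromo-2-methoxybenzene
Product: 11 (3R,4S,5R)-2-[4-(benzyloxy)-3-methoxyphenyl]-5-(3,4-dimethoxyphenyl)-3,4-dimethyltetrahydrofuran-2-ol (anomer mixture), via 4-benzyloxy-3-methoxyphenyllithium 10 (not isolated)
Conditions: 9, n-BuLi (1.2 equiv), THF, −78 °C; then 8, −78 °C; aq. NH4Cl
Reagents that add atoms: none
Why: Bromine–lithium exchange followed by single nucleophilic addition of the aryllithium to the lactone carbonyl should give the cyclic hemiketal, with C3–C5 untouched because addition at −78 °C outpaces α-deprotonation.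

Step 7
Reactants: 11 (3R,4S,5R)-2-[4-(benzyloxy)-3-methoxyphenyl]-5-(3,4-dimethoxyphenyl)-3,4-dimethyltetrahydrofuran-2-ol
Product: 13 (2S,3R,4S,5R)-2-[4-(benzyloxy)-3-methoxyphenyl]-5-(3,4-dimethoxyphenyl)-3,4-dimethyltetrahydrofuran, via oxocarbenium ion 12 (not isolated)
Conditions: Et3SiH (5 equiv, present from the start), BF3·OEt2 (2 equiv), CH2Cl2, −78 °C; cold NaHCO3 quench
Reagents that add atoms: none
Why: Ionic hydrogenation (silane reduction of a 2-aryl oxocarbenium ion), in which hydride should attack the ring face opposite the C3 methyl, C4 methyl and C5 aryl, so the new C2–H is cis to the other three ring hydrogens and the aryl lands all-cis (2S).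

Step 8
Reactants: 13 (2S,3R,4S,5R)-2-[4-(benzyloxy)-3-methoxyphenyl]-5-(3,4-dimethoxyphenyl)-3,4-dimethyltetrahydrofuran
Product: 14 4-[(2S,3R,4S,5R)-5-(3,4-dimethoxyphenyl)-3,4-dimethyltetrahydrofuran-2-yl]-2-methoxyphenol
Conditions: H2 (1 atm), Pd/C (10 wt% Pd), EtOAc, rt
Reagents that add atoms: none
Why: Catalytic hydrogenolysis of the benzyl aryl ether should free the phenol, while the dialkyl benzylic C–O bonds of the ring are cleaved much more slowly at balloon pressure.

Step 9
Reactants: 1 3,4-dimethoxybenzaldehyde; 15 acetaldehyde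
Product: 16 (R)-1-(3,4-dimethoxyphenyl)-2-hydroxypropan-1-one
Conditions: benzaldehyde lyase (thiamine-diphosphate-dependent lyase), thiamine diphosphate, MgSO4, KH2PO4/K2HPO4 buffer pH 8 with DMSO (20 vol%), acetaldehyde in portions, 30 °C
Reagents that add atoms: none
Why: Thiamine-diphosphate-dependent lyase carboligation, in which the enzyme-bound acyl anion equivalent of the aromatic aldehyde adds to acetaldehyde inside the active site and should give the (R)-2-hydroxy ketone in high ee.

Step 10
Reactants: 14 4-[(2S,3R,4S,5R)-5-(3,4-dimethoxyphenyl)-3,4-dimethyltetrahydrofuran-2-yl]-2-methoxyphenol; 16 (R)-1-(3,4-dimethoxyphenyl)-2-hydroxypropan-1-one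
Product: 18 (S)-1-(3,4-dimethoxyphenyl)-2-{4-[(2S,3R,4S,5R)-5-(3,4-dimethoxyphenyl)-3,4-dimethyltetrahydrofuran-2-yl]-2-methoxyphenoxy}propan-1-one, via alkoxyphosphonium ion 17 (not isolated)
Conditions: PPh3 (1.5 equiv), DIAD (1.5 equiv), THF, 0 °C to rt
Reagents that add atoms: none
Why: Mitsunobu etherification, in which the phenol displaces the phosphonium-activated hydroxyl by SN2 (accelerated by the adjacent carbonyl), inverting the carbinol carbon from (R) to (S).

Step 11
Reactants: 18 (S)-1-(3,4-dimethoxyphenyl)-2-{4-[(2S,3R,4S,5R)-5-(3,4-dimethoxyphenyl)-3,4-dimethyltetrahydrofuran-2-yl]-2-methoxyphenoxy}propan-1-one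
Product: 19 (1R,2S)-1-(3,4-dimethoxyphenyl)-2-{4-[(2S,3R,4S,5R)-5-(3,4-dimethoxyphenyl)-3,4-dimethyltetrahydrofuran-2-yl]-2-methoxyphenoxy}propan-1-ol
Conditions: Zn(BH4)2, Et2O/THF, −20 to 0 °C; aq. NH4Cl
Reagents that add atoms: none
Why: Chelation-controlled (Cram chelate) hydride reduction, in which zinc bridges the carbonyl and aryloxy oxygens and hydride attacks from the side of the small α-hydrogen, which should give the erythro (1R,2S) alcohol.

Compound list
1 | 3,4-dimethoxybenzaldehyde | COc1ccc(C=O)cc1OC | starting material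
2 | isopropenylmagnesium bromide | CC(=C)[Mg]Br | starting material
3 | rac-1-(3,4-dimethoxyphenyl)-2-methylprop-2-en-1-ol | COc1ccc(C(O)C(C)=C)cc1OC | intermediate
4 | (R)-1-(3,4-dimethoxyphenyl)-2-methylprop-2-en-1-ol | COc1ccc([C@H](O)C(C)=C)cc1OC | intermediate
5 | methacryloyl chloride | CC(=C)C(=O)Cl | starting material
6 | (R)-1-(3,4-dimethoxyphenyl)-2-methylprop-2-en-1-yl 2-methylprop-2-enoate | COc1ccc([C@H](OC(=O)C(C)=C)C(C)=C)cc1OC | intermediate
7 | (S)-5-(3,4-dimethoxyphenyl)-3,4-dimethylfuran-2(5H)-one | COc1ccc([C@@H]2OC(=O)C(C)=C2C)cc1OC | intermediate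
8 | (3R,4S,5R)-5-(3,4-dimethoxyphenyl)-3,4-dimethyldihydrofuran-2(3H)-one | COc1ccc([C@@H]2OC(=O)[C@H](C)[C@@H]2C)cc1OC | intermediate
9 | 1-(benzyloxy)-4-bromo-2-methoxybenzene | COc1cc(Br)ccc1OCc1ccccc1 | starting material
10 | 4-benzyloxy-3-methoxyphenyllithium | [Li]c1ccc(OCc2ccccc2)c(OC)c1 | intermediate
11 | (3R,4S,5R)-2-[4-(benzyloxy)-3-methoxyphenyl]-5-(3,4-dimethoxyphenyl)-3,4-dimethyltetrahydrofuran-2-ol | COc1ccc([C@@H]2OC(O)(c3ccc(OCc4ccccc4)c(OC)c3)[C@H](C)[C@@H]2C)cc1OC | intermediate
12 | (3R,4S,5R)-2-[4-(benzyloxy)-3-methoxyphenyl]-5-(3,4-dimethoxyphenyl)-3,4-dimethyl-4,5-dihydro-3H-furan-1-ium (oxocarbenium ion) | COc1ccc([C@@H]2[O+]=C(c3ccc(OCc4ccccc4)c(OC)c3)[C@H](C)[C@@H]2C)cc1OC | intermediate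
13 | (2S,3R,4S,5R)-2-[4-(benzyloxy)-3-methoxyphenyl]-5-(3,4-dimethoxyphenyl)-3,4-dimethyltetrahydrofuran | COc1ccc([C@@H]2O[C@H](c3ccc(OCc4ccccc4)c(OC)c3)[C@H](C)[C@@H]2C)cc1OC | intermediate
14 | 4-[(2S,3R,4S,5R)-5-(3,4-dimethoxyphenyl)-3,4-dimethyltetrahydrofuran-2-yl]-2-methoxyphenol | COc1ccc([C@@H]2O[C@H](c3ccc(O)c(OC)c3)[C@H](C)[C@@H]2C)cc1OC | intermediate
15 | acetaldehyde | CC=O | starting material
16 | (R)-1-(3,4-dimethoxyphenyl)-2-hydroxypropan-1-one | COc1ccc(C(=O)[C@@H](C)O)cc1OC | intermediate
17 | {[(R)-1-(3,4-dimethoxyphenyl)-1-oxopropan-2-yl]oxy}triphenylphosphonium | COc1ccc(C(=O)[C@@H](C)O[P+](c2ccccc2)(c2ccccc2)c2ccccc2)cc1OC | intermediate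
18 | (S)-1-(3,4-dimethoxyphenyl)-2-{4-[(2S,3R,4S,5R)-5-(3,4-dimethoxyphenyl)-3,4-dimethyltetrahydrofuran-2-yl]-2-methoxyphenoxy}propan-1-one | COc1ccc(C(=O)[C@H](C)Oc2ccc([C@H]3O[C@@H](c4ccc(OC)c(OC)c4)[C@@H](C)[C@H]3C)cc2OC)cc1OC | intermediate
19 | (1R,2S)-1-(3,4-dimethoxyphenyl)-2-{4-[(2S,3R,4S,5R)-5-(3,4-dimethoxyphenyl)-3,4-dimethyltetrahydrofuran-2-yl]-2-methoxyphenoxy}propan-1-ol | COc1ccc([C@@H](O)[C@H](C)Oc2ccc([C@H]3O[C@@H](c4ccc(OC)c(OC)c4)[C@@H](C)[C@H]3C)cc2OC)cc1OC | target

Total step count: 11. Longest linear sequence: 10 steps (steps 1–8, 10, 11); step 9 is a one-step branch.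

Steps most likely to fail

Step 4. The catalyst may decompose before two hindered 1,1-disubstituted alkenes, one of them electron-poor, have turned over, leaving unreacted diene or oligomer. Fallback from 4: esterification with 2-(diethoxyphosphoryl)propanoic acid (DCC, DMAP, CH2Cl2) should give (R)-1-(3,4-dimethoxyphenyl)-2-methylprop-2-en-1-yl 2-(diethoxyphosphoryl)propanoate F1. Oxidative cleavage of the isopropenyl alkene (K2OsO4·2H2O cat., NaIO4, 2,6-lutidine, dioxane/H2O) should then give (S)-1-(3,4-dimethoxyphenyl)-2-oxopropyl 2-(diethoxyphosphoryl)propanoate F2. An intramolecular Horner–Wadsworth–Emmons olefination under mild base (LiCl, iPr2NEt, MeCN, 0 °C) closes the same C3=C4 bond and comes back to 7.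

Step 7. The oxocarbenium ion may epimerise at C3 through its enol ether before hydride capture, driven by relief of the all-cis strain. Fallback from 11: acid-catalysed dehydration (camphorsulfonic acid cat., 4 Å molecular sieves, CH2Cl2) should give (2R,3S)-5-[4-(benzyloxy)-3-methoxyphenyl]-2-(3,4-dimethoxyphenyl)-3,4-dimethyl-2,3-dihydrofuran F3, in which the former C3 is planar and no longer at risk. Hydrogenation (H2, Pd/C, EtOAc) should add both hydrogens to the enol ether from the face opposite the neighbouring methyl and aryl and cleave the benzyl ether in the same operation, so the route is rejoined at 14.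

Step 10. Configuration at the carbinol carbon may be lost by enolisation of the activated hydroxy ketone, or elimination may compete with substitution at the hindered phenol. Fallback from 16: tosylation (TsCl, pyridine, 0 °C) should give (R)-1-(3,4-dimethoxyphenyl)-1-oxopropan-2-yl 4-methylbenzenesulfonate F4. SN2 displacement by the phenoxide of 14 (K2CO3, DMF, rt) proceeds with inversion and comes back to 18.

Further compounds
F1 | step 4 | (R)-1-(3,4-dimethoxyphenyl)-2-methylprop-2-en-1-yl 2-(diethoxyphosphoryl)propanoate | COc1ccc([C@H](OC(=O)C(C)P(=O)(OCC)OCC)C(C)=C)cc1OC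
F2 | step 4 | (S)-1-(3,4-dimethoxyphenyl)-2-oxopropyl 2-(diethoxyphosphoryl)propanoate | COc1ccc([C@H](OC(=O)C(C)P(=O)(OCC)OCC)C(C)=O)cc1OC
F3 | step 7 | (2R,3S)-5-[4-(benzyloxy)-3-methoxyphenyl]-2-(3,4-dimethoxyphenyl)-3,4-dimethyl-2,3-dihydrofuran | COc1ccc([C@@H]2OC(c3ccc(OCc4ccccc4)c(OC)c3)=C(C)[C@@H]2C)cc1OC
F4 | step 10 | (R)-1-(3,4-dimethoxyphenyl)-1-oxopropan-2-yl 4-methylbenzenesulfonate | COc1ccc(C(=O)[C@@H](C)OS(=O)(=O)c2ccc(C)cc2)cc1OC
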